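(Readings and results were generated by integration for substances that don't exist; noise was put on by code.)

Start from the leftover: the part of the charge that the green flask can still turn into target.

| flask | solid substrate | temperature | remark | time |
|---|---|---|---|---|
| green | 0.80 M | 5 °C | the very flask that is asked about, followed so far |  |
| amber | 1.6 M | 0 °C | run made earlier |  |
| flask | 0.80 M | 5 °C |  | 8.0 h |

- green (time / h: target / %, solid substrate / %): 0.500: 54.3, 0; 1.33: 68.0, 0.1; 3.00: 70.9, 0; 6.00: 71.1, 0
- amber (time / h: target / %, solid substrate / %): 0.667: 32.0, 0.1; 1.33: 40.1, 0.4; 2.00: 44.5, 0; 3.00: 46.4, 0

(standard deviation of a reading: 0.5 percentage points)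

- target, in percent of the solid substrate first charged, at 8.0 h
- what to do for the largest gain in target; "none" if nothing gains more than 2 percentage points (midnight / dawn / winter / none)
- target present, with what was taken out counted in, in percent of the solid substrate first charged, after midnight
- target present, with what was taken out counted in, in percent of the solid substrate first charged, after dawn

- midnight: at 8.0 h raise the temperature by 15 K, then wait 8.0 h
- dawn: at 8.0 h take out 90 % of the target then present, then wait 8.0 h
- winter: change nothing and wait 8.0 h more

- percent here means solid substrate units held: one side product counts as two
- solid substrate is a solid; its amount is given per volume of the solution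
- target that was removed still counts
- steps under discussion: starting material + target -> side product; starting material -> target; solid substrate <-> starting material; intermediate B -> target; starting material <-> intermediate B; starting material <-> intermediate A
- at the start none of the solid substrate is in solution

Measure the leftover as the gap between a green target reading and the last one, 71.1 %. That gap falls from 17 percentage points at 0.500 h to 3.1 points at 1.33 h, so take 0.491 h as the leftover's lifetime, the time constant of its exponential fall.

Now bracket the target at 8.0 h. For the floor, note that target leaves by one listed step, which needs starting material, so allow the last reading less twice the scatter: 70.1 %. For the ceiling, suppose a slower tail hides in the flat stretch. Take the rise from 3.00 h to 6.00 h plus twice the scatter of a difference, and continue it to 8.0 h: 72.2 %.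

Then tighten by hand. From 1.33 h to 8.0 h lie 13.6 lifetimes, which leaves a gap far smaller than the 2 points an option must gain. My own reckoning is therefore 71.1 % and no useful option.

The forecast says 71.1 %, between 70.5 % and 71.8 %, inside this bracket. It chooses none, with 71.2 % after midnight and 71.2 % after dawn, and adds: “A small, slowly releasing store can't be strictly excluded”.

The green flask gives 71.1 % and none: midnight, dawn and winter each gain 0 points, leaving 71.1 % after midnight and 71.1 % after dawn.

    starting material + target → side product (k = 0.00150 L mol⁻¹ s⁻¹, Ea = 49.0 kJ mol⁻¹)
    starting material → target (k = 0.00250 s⁻¹, Ea = 90.0 kJ mol⁻¹)
    solid substrate ⇌ starting material, rate k3*(cs3 - [starting material]) while solid is left; crystals form when [starting material] > cs3 (solubility = 0.540 M, k = 0.00220 s⁻¹)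
    intermediate B → target (k = 3.50 × 10⁻⁴ s⁻¹, Ea = 80.0 kJ mol⁻¹)
    starting material ⇌ intermediate B (K = 0.510, k = 0.00110 s⁻¹, Ea = 84.0 kJ mol⁻¹, ΔH = −11.0 kJ mol⁻¹)
    starting material ⇌ intermediate A (K = 2.30, k = 0.00270 s⁻¹, Ea = 73.0 kJ mol⁻¹, ΔH = −68.0 kJ mol⁻¹)
    (constants at 5 °C)

Carry the lifetime through the green flask: starting material and both intermediates hold 16.3 % at 0.800 h, which the lifetime reckons down to 0.0241 % by 4.00 h, and at that time the green flask has intermediate A at 0.0153 %. The missing target sits in 28.9 % of side product, and the run without that loss reaches >99.9 %. In a neighbour flask kept at −20 °C, the asked time counts 16.3 green lifetimes, yet intermediate A, that flask's resting state, holds 55.8 %, and starting material with both intermediates holds 63.0 %.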